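**The task.** A small charge of second catalyst, 0.12 mol%, stood in each of four flasks, and I had to say how the order of addition would change their product.

common to all: free catalyst 0.47 mol%

|  | substrate | partner | second catalyst | remark | time |
|---|---|---|---|---|---|
| south | 0.050 M | 1.8 equiv | 0.12 mol% | run made earlier |  |
| west | 0.050 M | 1.2 equiv | 0.12 mol% | run made earlier |  |
| south-west | 0.050 M | 2.7 equiv | 0.12 mol% | run made earlier |  |
| north | 0.050 M | 1.8 equiv | 0.24 mol% | run made earlier |  |
| Thursday's | 0.050 M | 1.80 equiv | 0.12 mol% | everything together at the start | 2.5 d |
| Monday's | 0.050 M (fed, over 12 h) | 1.80 equiv | 0.12 mol% | all else is in the flask from the start; the feed brings no volume worth counting | 2.5 d |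
| Saturday's | 0.050 M | 1.80 equiv (in portions, 4, over 12 h) | 0.12 mol% | first portion at the start, last at 12 h | 2.5 d |
| Friday's | 0.050 M | 1.80 equiv (fed, over 12 h) | 0.12 mol% | all else is in the flask from the start; the feed brings no volume worth counting | 2.5 d |

| run | time / d | product / % | substrate / % |
|---|---|---|---|
| south | 0.208 | 59 | 15 |
| south | 0.333 | 67 | 5 |
| south | 0.500 | 72 | 4 |
| south | 0.833 | 68 | 2 |
| south | 1.67 | 71 | 4 |
| south | 2.50 | 70 | 2 |
| west | 0.500 | 59 | 7 |
| west | 1.04 | 60 | 7 |
| west | 1.67 | 60 | 7 |
| west | 2.08 | 58 | 3 |
| west | 2.50 | 59 | 4 |
| west | 3.00 | 59 | 4 |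
| south-west | 0.500 | 79 | 2 |
| south-west | 1.04 | 81 | 2 |
| south-west | 1.67 | 78 | 3 |
| south-west | 2.08 | 80 | 3 |
| south-west | 2.50 | 81 | 1 |
| south-west | 3.00 | 80 | 0 |
| north | 0.250 | 78 | 7 |
| north | 0.417 | 82 | 4 |
| north | 0.833 | 85 | 2 |
| north | 1.67 | 83 | 1 |
| north | 3.00 | 84 | 1 |

(readings scatter by 1.5 percentage points)

- steps under discussion: intermediate -> decomposed reagent; substrate + free catalyst <-> free catalyst + intermediate; free catalyst -> spent catalyst A; free catalyst + product -> spent catalyst B; partner + second catalyst + intermediate -> second catalyst + product

- the flask that comes out highest in amount of product, in percent of the substrate charged, or "all alike" when all lie within 1.5 percentage points (Thursday's / Monday's / Saturday's / Friday's / all alike)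
- product at the end, in percent of the substrate charged, Thursday's
- product at the end, in percent of the substrate charged, Monday's
- product at the end, in percent of the substrate charged, Saturday's
- product at the end, in percent of the substrate charged, Friday's

**Frozen partner.** Of the steps under discussion, intermediate has two forward exits, with partner and second catalyst to product or alone to decomposed reagent, and it can also fall back to substrate with free catalyst. So I froze [partner] at its midpoint and defined κ, the trapping constant, as product over material lost, per molar partner: a selectivity factor. South gave 34.5 M⁻¹, west 35.2 M⁻¹ and south-west 34.8 M⁻¹. North, with 0.24 mol%, read 81.2 M⁻¹, so κ goes with second catalyst.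

**The curves.** Thursday's repeats south: product climbs to 59% by 0.208 d, bends at 0.333 d with substrate at 5%, and lies near 70%. Friday's curve starts flat, since [partner] starts at nil. The two forward exits cross at [partner] = 1/κ, which the feed alone reaches at 0.161 d, earlier than south's bend. Assuming south's pace of turnover, the mean fed up to that bend is 0.0300 M. Taking off half the product made and solving for the level, I reckoned 40.0% for Friday's.

**The forecast.** It named Thursday's highest, with 70%, 60%, 40% and 32% in the order Thursday's, Monday's, Saturday's, Friday's. For Friday's, lower than my level, its ground was that “partner is scarcer still early on”.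

**The result.** Thursday's came out highest: 69.9%, then Monday's 56.5%, Saturday's 44.9% and Friday's 41.7%, which is 9.7 percentage points above the forecast.

    intermediate → decomposed reagent (k = 0.00558 min⁻¹)
    substrate + free catalyst ⇌ free catalyst + intermediate (K = 0.526, k = 192 M⁻¹ min⁻¹)
    free catalyst → spent catalyst A (k = 0.00389 min⁻¹)
    free catalyst + product → spent catalyst B (k = 0.0195 M⁻¹ min⁻¹)
    partner + second catalyst + intermediate → second catalyst + product (k = 3390 M⁻² min⁻¹)

**Partner seen.** Friday's held 41.7% product against 51.7% decomposed reagent, so κ puts the partner its intermediate met at 0.0234 M, less than the 0.0347 M mean of its first 12 h. Without the passing of intermediate into decomposed reagent, the gap between Thursday's and Friday's shrinks from 28 points to 11 points, the largest single effect but not the whole. Friday's neighbour, with its charge of second catalyst cut to 0.048 mol%, has κ scaled to 13.8 M⁻¹; its 27.6% product against 62.9% decomposed reagent gives 0.0318 M.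

The numbers in the tables stem from a simulated flask for substances that don't exist, and the scatter is random.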